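**Retrosynthetic overview**
1. (+)-Myristinin A ⇐ hydrogenolysis of its penta-O-benzyl ether; the three benzene rings (ring A, ring B and the acylphloroglucinol ring D) are bought, and only the dihydropyran ring C is made, in the penultimate step.
2. Ring C ⇐ Pd-catalysed intramolecular aryl C–O coupling of a (1S,3S)-1,3,3-triarylpropan-1-ol whose ring A carries an ortho chloride (retention at C2); the carbinol comes from a catalyst-controlled ketone reduction.
3. Key bond C4–ring D ⇐ stereoretentive Suzuki–Miyaura coupling of an enantioenriched β-boryl ketone with the iodide of tribenzylated lauroylphloroglucinol. The boronate is a boron homoenolate: the enone β-carbon, normally an electrophile, acts as the nucleophile towards the electrophilic ipso carbon of the aryl iodide.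
4. β-Boryl ketone ⇐ Cu-catalysed asymmetric conjugate borylation of a chalcone (Claisen–Schmidt); aryl iodide ⇐ acylation, then iodination of 1,3,5-tris(benzyloxy)benzene.

Assumption: the ligand enantiomer named in step 5 is taken to give the (R)-boronate (checked by oxidising a sample to the β-hydroxy ketone); if the (S)-boronate forms, the mirror-image ligand is used and nothing else changes.

**Step 1**
Reactants: 1 1,3,5-tris(benzyloxy)benzene + 2 dodecanoic acid (lauric acid)
Product: 4 1-[2,4,6-tris(benzyloxy)phenyl]dodecan-1-one, via dodecanoic trifluoroacetic anhydride 3 (not isolated)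
Conditions: (CF3CO)2O (2.5 equiv), CH2Cl2, 0 °C to rt
Reagents that add atoms: none
Why: Friedel–Crafts acylation by the mixed anhydride formed in the flask; the trialkoxybenzene reacts without a metal Lewis acid, which spares the benzyl ethers, and the new ketone deactivates the ring against a second acylation.

**Step 2**
Reactants: 4 1-[2,4,6-tris(benzyloxy)phenyl]dodecan-1-one
Product: 5 1-[2,4,6-tris(benzyloxy)-3-iodophenyl]dodecan-1-one
Conditions: NIS (1.05 equiv), CF3CO2H (cat.), MeCN, 0 °C to rt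
Reagents that add atoms: N-iodosuccinimide, O=C1CCC(=O)N1I
Why: Electrophilic aromatic iodination; the two free ring positions are equivalent and each is activated by two ortho and one para benzyloxy groups, so one equivalent gives a single mono-iodide.

**Step 3**
Reactants: 6 2-chloro-4-hydroxybenzaldehyde
Product: 7 4-(benzyloxy)-2-chlorobenzaldehyde
Conditions: BnBr, K2CO3, DMF, rt
Reagents that add atoms: benzyl bromide, BrCc1ccccc1
Why: Williamson ether synthesis on the acidic para-formyl phenol; the aryl chloride is inert.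

**Step 4**
Reactants: 7 4-(benzyloxy)-2-chlorobenzaldehyde + 8 1-[4-(benzyloxy)phenyl]ethan-1-one
Product: 10 (E)-3-[4-(benzyloxy)-2-chlorophenyl]-1-[4-(benzyloxy)phenyl]prop-2-en-1-one, via racemic aldol adduct 9 (not isolated)
Conditions: NaOH (aq), EtOH/THF, rt
Reagents that add atoms: none
Why: Claisen–Schmidt condensation of a non-enolisable aldehyde with an aryl methyl ketone; E1cB dehydration of the aldol gives the conjugated E-enone.

**Step 5**
Reactants: 10 (E)-3-[4-(benzyloxy)-2-chlorophenyl]-1-[4-(benzyloxy)phenyl]prop-2-en-1-one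
Product: 11 (3R)-3-[4-(benzyloxy)-2-chlorophenyl]-1-[4-(benzyloxy)phenyl]-3-(4,4,5,5-tetramethyl-1,3,2-dioxaborolan-2-yl)propan-1-one
Conditions: CuCl (5 mol %), NaOt-Bu (10 mol %), (S)-1-[(R)-2-(diphenylphosphino)ferrocenyl]ethyldicyclohexylphosphine (6 mol %), B2pin2 (1.1 equiv), MeOH (2 equiv), THF, rt
Reagents that add atoms: bis(pinacolato)diboron, CC1(C)OB(OC1(C)C)B1OC(C)(C)C(C)(C)O1
Why: Copper-catalysed asymmetric conjugate borylation; the chiral bisphosphine–copper boryl adds boron to one enantiotopic face of the enone β-carbon and MeOH protonates the copper enolate, which sets the C–B stereocentre and reverses the polarity of that carbon.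

**Step 6**
Reactants: 11 (3R)-β-boryl ketone + 5 1-[2,4,6-tris(benzyloxy)-3-iodophenyl]dodecan-1-one
Product: 12 (3S)-3-[4-(benzyloxy)-2-chlorophenyl]-1-[4-(benzyloxy)phenyl]-3-[2,4,6-tris(benzyloxy)-3-dodecanoylphenyl]propan-1-one
Conditions: Pd2(dba)3 (5 mol %), PPh3 (80 mol %), Ag2O (1.5 equiv), DME, 85 °C
Reagents that add atoms: none
Why: Proposed new method: the β-boryl ketone is a configurationally fixed homoenolate whose β-carbon (electrophilic in the parent enone) is transferred as a nucleophile to the arylpalladium iodide formed by oxidative addition of 5 to zerovalent palladium, with Ag2O giving a closed, B–O–Pd-linked transmetalation that runs with retention and excess PPh3 favouring reductive elimination over β-hydride elimination, so the (R)-C–B centre becomes the (S)-diarylmethine (same spatial arrangement, only the priorities change); the closest known reaction type is the stereoretentive Ag2O-promoted Suzuki–Miyaura coupling of enantioenriched secondary benzylic and dibenzylic pinacol boronates with aryl iodides, together with couplings of β-trifluoroborato carbonyl compounds, neither yet shown for a chiral β-boryl ketone with a 2,6-dioxygenated aryl iodide.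

**Step 7**
Reactants: 12 (3S)-triaryl ketone
Product: 13 (1S,3S)-3-[4-(benzyloxy)-2-chlorophenyl]-1-[4-(benzyloxy)phenyl]-3-[2,4,6-tris(benzyloxy)-3-dodecanoylphenyl]propan-1-ol
Conditions: RuCl[(S,S)-TsDPEN](p-cymene) (2 mol %), HCO2H/Et3N (5:2), CH2Cl2, 35 °C
Reagents that add atoms: none
Why: Noyori asymmetric transfer hydrogenation; the (S,S)-catalyst delivers hydride to the face of the aryl alkyl ketone that gives the (S)-1-arylalkanol under catalyst control, while the dodecanoyl ketone flanked by two ortho benzyloxy groups is too hindered to react.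

**Step 8**
Reactants: 13 (1S,3S)-chloro alcohol
Product: 14 1-{2,4,6-tris(benzyloxy)-3-[(2S,4R)-7-(benzyloxy)-2-[4-(benzyloxy)phenyl]-3,4-dihydro-2H-chromen-4-yl]phenyl}dodecan-1-one
Conditions: Pd(OAc)2 (5 mol %), t-BuXPhos (10 mol %), Cs2CO3 (2 equiv), toluene, 90 °C
Reagents that add atoms: none
Why: Intramolecular palladium-catalysed aryl C–O coupling (Buchwald–Hartwig etherification) closes ring C; only the O–H bond of the carbinol reacts, so C2 keeps its configuration and C4 is untouched, and ring A alone carries a halide, so ring D cannot close instead.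

**Step 9**
Reactants: 14 penta-O-benzyl myristinin A
Product: 15 (+)-myristinin A
Conditions: H2 (1 atm), Pd(OH)2/C, EtOAc/MeOH, rt
Reagents that add atoms: none
Why: Catalytic hydrogenolysis of five aryl benzyl ethers under neutral conditions, which avoids the acid that would ionise C2–O or C4–aryl; both stereocentres are untouched.

**Compound list**
1 | 1,3,5-tris(benzyloxy)benzene | c1c(OCc2ccccc2)cc(OCc2ccccc2)cc1OCc1ccccc1 | starting material
2 | dodecanoic acid (lauric acid) | CCCCCCCCCCCC(=O)O | starting material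
3 | dodecanoic trifluoroacetic anhydride | CCCCCCCCCCCC(=O)OC(=O)C(F)(F)F | intermediate
4 | 1-[2,4,6-tris(benzyloxy)phenyl]dodecan-1-one | CCCCCCCCCCCC(=O)c1c(OCc2ccccc2)cc(OCc2ccccc2)cc1OCc1ccccc1 | intermediate
5 | 1-[2,4,6-tris(benzyloxy)-3-iodophenyl]dodecan-1-one | CCCCCCCCCCCC(=O)c1c(OCc2ccccc2)c(I)c(OCc2ccccc2)cc1OCc1ccccc1 | intermediate
6 | 2-chloro-4-hydroxybenzaldehyde | O=Cc1ccc(O)cc1Cl | starting material
7 | 4-(benzyloxy)-2-chlorobenzaldehyde | O=Cc1ccc(OCc2ccccc2)cc1Cl | intermediate
8 | 1-[4-(benzyloxy)phenyl]ethan-1-one | CC(=O)c1ccc(OCc2ccccc2)cc1 | starting material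
9 | 3-[4-(benzyloxy)-2-chlorophenyl]-1-[4-(benzyloxy)phenyl]-3-hydroxypropan-1-one (racemic aldol adduct) | O=C(CC(O)c1ccc(OCc2ccccc2)cc1Cl)c1ccc(OCc2ccccc2)cc1 | intermediate
10 | (E)-3-[4-(benzyloxy)-2-chlorophenyl]-1-[4-(benzyloxy)phenyl]prop-2-en-1-one | O=C(/C=C/c1ccc(OCc2ccccc2)cc1Cl)c1ccc(OCc2ccccc2)cc1 | intermediate
11 | (3R)-3-[4-(benzyloxy)-2-chlorophenyl]-1-[4-(benzyloxy)phenyl]-3-(4,4,5,5-tetramethyl-1,3,2-dioxaborolan-2-yl)propan-1-one | CC1(C)OB(OC1(C)C)[C@@H](c1ccc(OCc2ccccc2)cc1Cl)CC(=O)c1ccc(OCc2ccccc2)cc1 | intermediate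
12 | (3S)-3-[4-(benzyloxy)-2-chlorophenyl]-1-[4-(benzyloxy)phenyl]-3-[2,4,6-tris(benzyloxy)-3-dodecanoylphenyl]propan-1-one | CCCCCCCCCCCC(=O)c1c(OCc2ccccc2)cc(OCc2ccccc2)c([C@@H](c2ccc(OCc3ccccc3)cc2Cl)CC(=O)c2ccc(OCc3ccccc3)cc2)c1OCc1ccccc1 | intermediate
13 | (1S,3S)-3-[4-(benzyloxy)-2-chlorophenyl]-1-[4-(benzyloxy)phenyl]-3-[2,4,6-tris(benzyloxy)-3-dodecanoylphenyl]propan-1-ol | CCCCCCCCCCCC(=O)c1c(OCc2ccccc2)cc(OCc2ccccc2)c([C@@H](c2ccc(OCc3ccccc3)cc2Cl)C[C@@H](c2ccc(OCc3ccccc3)cc2)O)c1OCc1ccccc1 | intermediate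
14 | 1-{2,4,6-tris(benzyloxy)-3-[(2S,4R)-7-(benzyloxy)-2-[4-(benzyloxy)phenyl]-3,4-dihydro-2H-chromen-4-yl]phenyl}dodecan-1-one | CCCCCCCCCCCC(=O)c1c(OCc2ccccc2)cc(OCc2ccccc2)c([C@@H]2C[C@@H](c3ccc(OCc4ccccc4)cc3)Oc3cc(OCc4ccccc4)ccc32)c1OCc1ccccc1 | intermediate
15 | (+)-myristinin A, 1-{2,4,6-trihydroxy-3-[(2S,4R)-7-hydroxy-2-(4-hydroxyphenyl)-3,4-dihydro-2H-chromen-4-yl]phenyl}dodecan-1-one | CCCCCCCCCCCC(=O)c1c(O)cc(O)c([C@@H]2C[C@@H](c3ccc(O)cc3)Oc3cc(O)ccc32)c1O | target

**Step count**
Total step count: 9. Longest linear sequence: 7 steps (steps 3 to 9, from 6 to 15).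

**Three steps most likely to fail**

Step 6 (key coupling). The aryl iodide has two ortho benzyloxy groups and a neighbouring acyl group, so transmetalation of the secondary benzylic boronate may lose out to protodeboronation or β-hydride elimination back to the chalcone. The fallback sets out from 11 (with an iodide made from 1) and comes back at 12. Compound 1 is iodinated (NIS, cat. CF3CO2H, MeCN) to 1,3,5-tris(benzyloxy)-2-iodobenzene F1. This smaller, acyl-free partner is coupled with 11 under the step 6 conditions to give (3S)-3-[4-(benzyloxy)-2-chlorophenyl]-1-[4-(benzyloxy)phenyl]-3-[2,4,6-tris(benzyloxy)phenyl]propan-1-one F2. Acylation of F2 with lauric acid 2 and (CF3CO)2O (via 3, CH2Cl2, 0 °C) at either of the two equivalent free positions of the trialkoxy ring then gives 12. The acyl group is thus installed after, not before, the C4–aryl bond.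

Step 8 (ring C closure). Oxidative addition into the hindered aryl chloride may be slow, and the palladium alkoxide of a secondary benzylic alcohol can undergo β-hydride elimination back to ketone 12. The fallback sets out from 12 and comes back at 14, closing the ring by SN2 at C2 instead of by aryl C–O coupling. The chloride of 12 is exchanged for hydroxyl (Pd2(dba)3, t-BuXPhos, KOH, dioxane/H2O, 100 °C, neutral work-up) to give (3R)-3-[4-(benzyloxy)-2-hydroxyphenyl]-1-[4-(benzyloxy)phenyl]-3-[2,4,6-tris(benzyloxy)-3-dodecanoylphenyl]propan-1-one F3. Transfer hydrogenation with the mirror-image catalyst RuCl[(R,R)-TsDPEN](p-cymene) in HCO2H/Et3N gives (1R,3R)-3-[4-(benzyloxy)-2-hydroxyphenyl]-1-[4-(benzyloxy)phenyl]-3-[2,4,6-tris(benzyloxy)-3-dodecanoylphenyl]propan-1-ol F4. Mitsunobu cyclisation (PPh3, DIAD, THF, 0 °C) then lets the ring A phenol displace the activated carbinol with inversion, giving 14.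

Step 1 (acylation). Trifluoroacetic acid set free in the flask can cleave or migrate the benzyl groups of the very electron-rich ring. The fallback sets out from 2 and comes back at 4, acylating the free triphenol first and benzylating afterwards. Lauric acid 2 and phloroglucinol are heated in BF3·OEt2 (90 °C) to give 1-(2,4,6-trihydroxyphenyl)dodecan-1-one F5. Exhaustive O-benzylation of F5 (BnBr, K2CO3, DMF, 70 °C) gives 4.

**Further compounds**
F1 | step 6 | 1,3,5-tris(benzyloxy)-2-iodobenzene | Ic1c(OCc2ccccc2)cc(OCc2ccccc2)cc1OCc1ccccc1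
F2 | step 6 | (3S)-3-[4-(benzyloxy)-2-chlorophenyl]-1-[4-(benzyloxy)phenyl]-3-[2,4,6-tris(benzyloxy)phenyl]propan-1-one | c1c(OCc2ccccc2)cc(OCc2ccccc2)c([C@@H](c2ccc(OCc3ccccc3)cc2Cl)CC(=O)c2ccc(OCc3ccccc3)cc2)c1OCc1ccccc1
F3 | step 8 | (3R)-3-[4-(benzyloxy)-2-hydroxyphenyl]-1-[4-(benzyloxy)phenyl]-3-[2,4,6-tris(benzyloxy)-3-dodecanoylphenyl]propan-1-one | CCCCCCCCCCCC(=O)c1c(OCc2ccccc2)cc(OCc2ccccc2)c([C@@H](c2ccc(OCc3ccccc3)cc2O)CC(=O)c2ccc(OCc3ccccc3)cc2)c1OCc1ccccc1
F4 | step 8 | (1R,3R)-3-[4-(benzyloxy)-2-hydroxyphenyl]-1-[4-(benzyloxy)phenyl]-3-[2,4,6-tris(benzyloxy)-3-dodecanoylphenyl]propan-1-ol | CCCCCCCCCCCC(=O)c1c(OCc2ccccc2)cc(OCc2ccccc2)c([C@@H](c2ccc(OCc3ccccc3)cc2O)C[C@H](c2ccc(OCc3ccccc3)cc2)O)c1OCc1ccccc1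
F5 | step 1 | 1-(2,4,6-trihydroxyphenyl)dodecan-1-one | CCCCCCCCCCCC(=O)c1c(O)cc(O)cc1O
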